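**Assumption:** the target is drawn as one enol tautomer of the β‑diketone; keto–enol tautomers are treated as the same compound. Ring locants used below: C1 (O‑aryl), C2=C3(CH3), C4 (OH), C5, C6 (side chain); C7 is the side‑chain CH(CH3).

## Retrosynthetic overview

1. Target ⇒ Mitsunobu etherification (inversion at C1) of cyclohexenol 16 with mono‑TIPS curcumin 21, then global desilylation; 21 comes from two vanillin units and acetylacetone by two boron‑mediated condensations.
2. 16 ⇒ alkenyllithium opening of cis‑fused δ‑lactone 15 ⇒ L‑Selectride reduction/lactonisation of cyclohexenone 14 ⇒ ring‑closing metathesis (C2=C3) of acyclic enone‑diene 13.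
3. 13 ⇒ thioester/vinyl coupling from Evans alkylation product 11 ⇒ imide 10 (C7 from enzymatic desymmetrisation of dimethyl 3‑methylglutarate) + triflate 5 (C4 from Sharpless epoxidation of prenol).
4. Ring order: cyclohexene (RCM), then a temporary δ‑lactone that is reopened; no other rings are made.

## Route

### Branch A – C3–C5 electrophile (sets C4)

**Step 1**
Reactants: 1, prenol
Product: 2, [(2S)‑3,3‑dimethyloxiran‑2‑yl]methanol
Conditions: Ti(OiPr)4 (cat.), L‑(+)‑DET, t‑BuOOH, 4 Å MS, CH2Cl2, −20 °C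
Reagents that add atoms: tert‑butyl hydroperoxide, CC(C)(C)OO
Why: Sharpless asymmetric epoxidation; the L‑(+)‑tartrate catalyst gives the (2S)‑epoxy alcohol (future C4–O stereocentre, ~90–95% ee; the minor enantiomer becomes a separable diastereomer after step 8).

**Step 2**
Reactants: 2
Product: 3, (3R)‑3,4‑bis(tert‑butyldimethylsilyloxy)‑2‑methylbut‑1‑ene
Conditions: TBSOTf (2.3 equiv), 2,6‑lutidine, toluene, −78 → 0 °C; then DBU, rt
Reagents that add atoms: TBSOTf, CC(C)(C)[Si](C)(C)OS(=O)(=O)C(F)(F)F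
Why: O‑silylation followed by Noyori‑type silyl‑triflate epoxide → allyl silyl ether isomerisation; the tertiary C–O bond ionises and DBU removes a methyl proton, so the C–O bond at the stereocentre is untouched (retention).

**Step 3**
Reactants: 3
Product: 4, (2R)‑2‑(tert‑butyldimethylsilyloxy)‑3‑methylbut‑3‑en‑1‑ol
Conditions: CSA (cat.), MeOH/CH2Cl2, −10 °C
Reagents that add atoms: none
Why: Acid‑catalysed methanolysis removes the primary TBS ether much faster than the hindered secondary one (selective desilylation).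

**Step 4**
Reactants: 4
Product: 5, (2R)‑2‑(tert‑butyldimethylsilyloxy)‑3‑methylbut‑3‑en‑1‑yl triflate
Conditions: Tf2O, 2,6‑lutidine, CH2Cl2, −78 °C; cold silica plug, used at once
Reagents that add atoms: triflic anhydride, O=S(=O)(OS(=O)(=O)C(F)(F)F)C(F)(F)F
Why: Triflation of the primary alcohol gives an electrophile reactive enough for enolate alkylation at −78 °C, which a β‑silyloxy halide would not be.

### Branch B – C1/C6–C9 nucleophile (sets C7)

**Step 5**
Reactants: 6, 3‑methylglutaric acid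
Product: 7, dimethyl 3‑methylglutarate
Conditions: MeOH, H2SO4 (cat.), reflux
Reagents that add atoms: methanol, CO
Why: Fischer esterification of the cheap meso‑type diacid.

**Step 6**
Reactants: 7
Product: 8, (3R)‑5‑methoxy‑3‑methyl‑5‑oxopentanoic acid
Conditions: pig liver esterase, pH 7 phosphate buffer/MeOH (4:1), −10 °C, pH‑stat
Reagents that add atoms: water, O
Why: Enzymatic desymmetrisation hydrolyses one enantiotopic ester to give the (R)‑half‑ester (sets C7, ~95% ee).

**Step 7**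
Reactants: 8; 9, (4R)‑4‑benzyl‑1,3‑oxazolidin‑2‑one
Product: 10, methyl (3R)‑5‑[(4R)‑4‑benzyl‑2‑oxo‑oxazolidin‑3‑yl]‑3‑methyl‑5‑oxopentanoate
Conditions: PivCl, Et3N, THF, −20 °C; then 9/n‑BuLi, THF, −78 → 0 °C
Reagents that add atoms: none
Why: Mixed‑anhydride N‑acylation of the lithiated Evans auxiliary at the free acid terminus; the methyl ester is untouched.

### Main line

**Step 8**
Reactants: 10; 5
Product: 11, methyl (3S,4R,6S)‑4‑{[(4R)‑4‑benzyl‑2‑oxo‑oxazolidin‑3‑yl]carbonyl}‑6‑(TBSO)‑3,7‑dimethyloct‑7‑enoate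
Conditions: NaHMDS, THF, −78 °C; then 5, −78 → −40 °C
Reagents that add atoms: none
Why: Evans asymmetric alkylation; the chelated Z‑sodium enolate of the imide (more acidic than the ester) is alkylated on the face opposite the benzyl group, setting C6 as R.

**Step 9**
Reactants: 11
Product: 12, methyl (3S,4R,6S)‑6‑(TBSO)‑4‑[(ethylsulfanyl)carbonyl]‑3,7‑dimethyloct‑7‑enoate
Conditions: EtSH, n‑BuLi, THF, 0 °C
Reagents that add atoms: ethanethiol, CCS
Why: Lithium thiolate cleaves the hindered imide at the exocyclic carbonyl (auxiliary recovered) without touching the methyl ester.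

**Step 10**
Reactants: 12
Product: 13, methyl (3S,4R,6S)‑6‑(TBSO)‑3,7‑dimethyl‑4‑(prop‑2‑enoyl)oct‑7‑enoate
Conditions: CH2=CHSnBu3, Pd2(dba)3, P(2‑furyl)3, Cu(I) diphenylphosphinate, THF, 50 °C
Reagents that add atoms: tributyl(vinyl)stannane, C=C[Sn](CCCC)(CCCC)CCCC
Why: Liebeskind–Srogl‑type Pd/Cu thioester–stannane coupling gives the vinyl ketone under neutral conditions, so the α‑stereocentre (C6) is not epimerised and the ester survives.

**Step 11**
Reactants: 13
Product: 14, methyl (3S)‑3‑[(1R,5S)‑5‑(TBSO)‑4‑methyl‑2‑oxocyclohex‑3‑en‑1‑yl]butanoate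
Conditions: Hoveyda–Grubbs II (5 mol%), toluene (5 mM), 80 °C
Reagents that add atoms: none
Why: Ring‑closing metathesis of the vinyl ketone with the 1,1‑disubstituted alkene forms the six‑membered ring and its trisubstituted C2=C3 bond with loss of ethylene.

**Step 12**
Reactants: 14
Product: 15, (4S,4aR,6S,8aS)‑6‑(TBSO)‑4,7‑dimethyl‑3,4,4a,5,6,8a‑hexahydro‑2H‑chromen‑2‑one (cis‑fused δ‑lactone)
Conditions: L‑Selectride, THF, −78 °C; warm to rt; aq NH4Cl
Reagents that add atoms: none
Why: Bulky‑hydride 1,2‑reduction by equatorial attack on the half‑chair (C6 chain pseudo‑equatorial, C4–OTBS pseudo‑axial) gives the pseudo‑axial C1 alkoxide cis to the side chain (1S), which lactonises onto the methyl ester.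

**Step 13**
Reactants: 15
Product: 16, (6S)‑6‑[(1R,2S,5S)‑5‑(TBSO)‑2‑hydroxy‑4‑methylcyclohex‑3‑en‑1‑yl]‑2‑methylhept‑2‑en‑4‑one
Conditions: Me2C=CHLi (from Me2C=CHBr, t‑BuLi), THF, −78 °C; AcOH quench at −78 °C
Reagents that add atoms: (2‑methylprop‑1‑en‑1‑yl)lithium, [Li]C=C(C)C
Why: Mono‑addition of the alkenyllithium to the lactone gives a lactolate that is stable at −78 °C and collapses on work‑up, installing the enone and freeing the C1 hydroxyl in one step.

### Branch C – curcuminoid phenol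

**Step 14**
Reactants: 17, vanillin
Product: 18, 3‑methoxy‑4‑(triisopropylsilyloxy)benzaldehyde
Conditions: TIPSCl, imidazole, DMF, rt
Reagents that add atoms: TIPSCl, CC(C)[Si](Cl)(C(C)C)C(C)C
Why: Phenol silylation; the aryl TIPS ether survives the amine/boron condensation and dilute acid and is removed by fluoride at the end.

**Step 15**
Reactants: 17, vanillin; 19, acetylacetone (3 equiv)
Product: 20, feruloylacetone, (5E)‑6‑(4‑hydroxy‑3‑methoxyphenyl)hex‑5‑ene‑2,4‑dione
Conditions: B2O3, (n‑BuO)3B, n‑BuNH2, EtOAc, 70 °C; then 0.4 M HCl, 60 °C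
Reagents that add atoms: none
Why: Pabon boron‑complex aldol condensation; the boron chelate blocks the central carbon and excess diketone stops the reaction at the mono‑styryl stage.

**Step 16**
Reactants: 20; 18
Product: 21, mono‑O‑TIPS curcumin
Conditions: B2O3, (n‑BuO)3B, n‑BuNH2, EtOAc, 70 °C; then 0.4 M HCl, 50 °C
Reagents that add atoms: none
Why: A second Pabon condensation at the remaining terminal methyl gives the unsymmetrical curcuminoid with exactly one free phenol.

### Endgame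

**Step 17**
Reactants: 16; 21 (1.3 equiv)
Product: 22, bis‑silyl (C4‑O‑TBS, aryl‑O‑TIPS) ether of the target
Conditions: PPh3, DIAD, THF, 0 °C → rt
Reagents that add atoms: none
Why: Mitsunobu etherification; the phenol displaces the activated axial allylic C1–O with inversion (1S → 1R), giving the aryl ether trans to the side chain and cis to C4–O.

**Step 18**
Reactants: 22
Product: 23, bisabolocurcumin ether
Conditions: TBAF, AcOH, THF, 0 °C → rt
Reagents that add atoms: none
Why: Buffered fluoride removes the aryl TIPS and the allylic secondary TBS ether without base damage to the curcuminoid or acid ionisation of the allylic ether.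

## Compound list

1 | prenol (3‑methylbut‑2‑en‑1‑ol) | CC(C)=CCO | starting material
2 | [(2S)‑3,3‑dimethyloxiran‑2‑yl]methanol | CC1(C)[C@@H](O1)CO | intermediate
3 | (3R)‑3,4‑bis(TBSO)‑2‑methylbut‑1‑ene | C=C(C)[C@@H](O[Si](C)(C)C(C)(C)C)CO[Si](C)(C)C(C)(C)C | intermediate
4 | (2R)‑2‑(TBSO)‑3‑methylbut‑3‑en‑1‑ol | C=C(C)[C@@H](O[Si](C)(C)C(C)(C)C)CO | intermediate
5 | (2R)‑2‑(TBSO)‑3‑methylbut‑3‑en‑1‑yl triflate | C=C(C)[C@@H](O[Si](C)(C)C(C)(C)C)COS(=O)(=O)C(F)(F)F | intermediate
6 | 3‑methylglutaric acid | CC(CC(=O)O)CC(=O)O | starting material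
7 | dimethyl 3‑methylglutarate | COC(=O)CC(C)CC(=O)OC | intermediate
8 | (3R)‑5‑methoxy‑3‑methyl‑5‑oxopentanoic acid | OC(=O)C[C@@H](C)CC(=O)OC | intermediate
9 | (4R)‑4‑benzyl‑1,3‑oxazolidin‑2‑one | O=C1N[C@H](Cc2ccccc2)CO1 | starting material
10 | methyl (3R)‑5‑[(4R)‑4‑benzyl‑2‑oxo‑oxazolidin‑3‑yl]‑3‑methyl‑5‑oxopentanoate | O=C(C[C@@H](C)CC(=O)OC)N1C(=O)OC[C@H]1Cc1ccccc1 | intermediate
11 | methyl (3S,4R,6S)‑4‑{[(4R)‑4‑benzyl‑2‑oxo‑oxazolidin‑3‑yl]carbonyl}‑6‑(TBSO)‑3,7‑dimethyloct‑7‑enoate | C=C(C)[C@@H](O[Si](C)(C)C(C)(C)C)C[C@@H](C(=O)N1C(=O)OC[C@H]1Cc1ccccc1)[C@@H](C)CC(=O)OC | intermediate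
12 | methyl (3S,4R,6S)‑6‑(TBSO)‑4‑[(ethylsulfanyl)carbonyl]‑3,7‑dimethyloct‑7‑enoate | C=C(C)[C@@H](O[Si](C)(C)C(C)(C)C)C[C@@H](C(=O)SCC)[C@@H](C)CC(=O)OC | intermediate
13 | methyl (3S,4R,6S)‑6‑(TBSO)‑3,7‑dimethyl‑4‑(prop‑2‑enoyl)oct‑7‑enoate | C=C(C)[C@@H](O[Si](C)(C)C(C)(C)C)C[C@@H](C(=O)C=C)[C@@H](C)CC(=O)OC | intermediate
14 | methyl (3S)‑3‑[(1R,5S)‑5‑(TBSO)‑4‑methyl‑2‑oxocyclohex‑3‑en‑1‑yl]butanoate | O=C1C=C(C)[C@@H](O[Si](C)(C)C(C)(C)C)C[C@@H]1[C@@H](C)CC(=O)OC | intermediate
15 | (4S,4aR,6S,8aS)‑6‑(TBSO)‑4,7‑dimethyl‑3,4,4a,5,6,8a‑hexahydro‑2H‑chromen‑2‑one | O1[C@@H]2C=C(C)[C@@H](O[Si](C)(C)C(C)(C)C)C[C@@H]2[C@@H](C)CC1=O | intermediate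
16 | (6S)‑6‑[(1R,2S,5S)‑5‑(TBSO)‑2‑hydroxy‑4‑methylcyclohex‑3‑en‑1‑yl]‑2‑methylhept‑2‑en‑4‑one | O[C@@H]1C=C(C)[C@@H](O[Si](C)(C)C(C)(C)C)C[C@@H]1[C@@H](C)CC(=O)C=C(C)C | intermediate
17 | vanillin | COc1cc(C=O)ccc1O | starting material
18 | 3‑methoxy‑4‑(triisopropylsilyloxy)benzaldehyde | COc1cc(C=O)ccc1O[Si](C(C)C)(C(C)C)C(C)C | intermediate
19 | acetylacetone | CC(=O)CC(C)=O | starting material
20 | feruloylacetone | COc1cc(/C=C/C(=O)CC(C)=O)ccc1O | intermediate
21 | mono‑O‑TIPS curcumin | COc1cc(/C=C/C(=O)/C=C(O)/C=C/c2ccc(O)c(OC)c2)ccc1O[Si](C(C)C)(C(C)C)C(C)C | intermediate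
22 | C4‑O‑TBS, 4′‑O‑TIPS bisabolocurcumin ether | COc1cc(/C=C/C(=O)/C=C(O)/C=C/c2ccc(O[C@H]3C=C(C)[C@@H](O[Si](C)(C)C(C)(C)C)C[C@@H]3[C@@H](C)CC(=O)C=C(C)C)c(OC)c2)ccc1O[Si](C(C)C)(C(C)C)C(C)C | intermediate
23 | bisabolocurcumin ether | COc1cc(/C=C/C(=O)/C=C(O)/C=C/c2ccc(O[C@H]3C=C(C)[C@@H](O)C[C@@H]3[C@@H](C)CC(=O)C=C(C)C)c(OC)c2)ccc1O | target

## Step count

Total steps: 18.
Longest linear sequence: 12 (steps 1–4, 8–13, 17, 18), i.e. 12/18 = two thirds.

## Steps most likely to fail, with fallbacks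

1. **Step 8** (alkylation of the imide enolate with a β‑branched, β‑silyloxy triflate; slow SN2 or E2 possible). Fallback: alkylate 10 with prenyl bromide (routine Evans allylation), then create C4 on the main line by Shi asymmetric epoxidation of the prenyl group and the same R3SiOTf/DBU epoxide → allyl silyl ether isomerisation; steps 9–18 are unchanged.

2. **Step 12** (the reduction must give the pseudo‑axial alcohol; a wrong face gives the C1 epimer). Fallback: accept the equatorial alcohol from Luche reduction (NaBH4/CeCl3), saponify the methyl ester, and close lactone 15 by intramolecular Mitsunobu lactonisation, which inverts C1 and rejoins the route.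

3. **Step 17** (Mitsunobu of a hindered allylic alcohol with a phenol that also carries an acidic enolised β‑diketone; elimination or diketone alkylation possible). Fallback: couple 16 with vanillin (17) by Mitsunobu, then build the curcuminoid on the resulting aryl aldehyde by Pabon condensation with feruloylacetone (20), and finish with desilylation.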